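## Structural features

The target is the feruloyl ester of a 2,3,4-trisubstituted oxolane (ring A: O1, C2, C3, C4, C5). C2 carries a 4-hydroxy-3,5-dimethoxyphenyl group, C3 a CH2O arm acylated by (E)-ferulic acid, C4 a 4-hydroxy-3-methoxybenzyl group, and C5 is an unsubstituted methylene bonded to O1. The three stereocentres are contiguous, C2 (S), C3 (R) and C4 (R), with the C2 aryl group and the C3 arm trans and the C3 and C4 arms cis. The fragile elements are the three free phenols, the benzylic C2–O1 ether (para-oxygenated, so it ionises under acid with epimerisation, ring opening or Friedel–Crafts closure) and the cinnamate ester, which is base-sensitive and whose alkene excludes a hydrogenolytic end game. The real difficulty is the contra-thermodynamic 3,4-cis relation beside the 2,3-trans one, together with telling apart the two one-carbon branches at C3 (oxygenated) and C4 (arylated). The key step exploits the fact that C3 and C4 each bear exactly one exocyclic carbon: with C5 raised to a lactone carbonyl, C4 and C3 are the α- and β-carbons and the aryl-bearing C2 the γ-carbon of a butyrolactone. Both branches can then be delivered to a butenolide in one conjugate addition–enolate trapping operation, and C2 steers C3 and, through C3, C4.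

## Logic of the disconnections

24 ⇒ 23. The three phenolic O–H bonds are traced back to O–Si bonds. The phenols then never meet the organometallic, hydride or oxidative steps, and a single fluoride treatment unmasks all of them. The forward step must be buffered so that the cinnamate ester and the benzylic ether survive; this choice excludes hydrogenolytic or strongly acidic protecting groups from the outset.

23 ⇒ 19 + 22. The acyl C–O bond of the ester is cut. This removes nine carbons in a convergent step and leaves a ring fragment with only one hydroxyl, so the acylation needs no selectivity. The forward step must be a mild, non-epimerising esterification of a β-branched primary alcohol.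

19 ⇒ 17. The C3–CH2OH arm is traced through 18 to the vinyl group of 17; in the forward sense the C=C bond is cleaved and one carbon is lost. A vinyl group is inert to the hydride, sulfonylation and base steps before it, and it keeps the diol stage free of a second primary hydroxyl. The forward step must spare two electron-rich arenes and must reduce 18 before its C3 centre epimerises.

17 ⇒ 15 ⇒ 14. The O1–C5 bond is cut, giving 15, and 15 is the hydride reduction product of 14. Closing the ring at the primary carbon C5 (through 16) means the C2–O bond is never broken, so the C2 configuration is carried over unchanged. The forward steps must reduce 14 faster than its cis α-centre enolises, and must activate the primary hydroxyl without touching the ionisable benzylic one.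

14 ⇒ 13. The C4–H bond is cut, returning the trigonal C4 of 13. The troublesome 3,4-cis relation is thereby reduced to a question of which face of C4 receives a proton. The forward step must be a conjugate hydride delivery that leaves the vinyl group alone (which excludes catalytic hydrogenation), followed by protonation anti to the C3 vinyl group under kinetic control.

13 ⇒ 6 + 9 + 8. The C3–vinyl bond and the C4=CH(aryl) bond are cut. The whole carbon skeleton of the ring fragment falls apart into three simple pieces, and only one stereocentre (C2 in 6) remains to be made by asymmetric synthesis. The forward step must add 1,4 and anti to the aryl group without removing the acidic C2–H of 6, and must trap the enolate with 8 before it is protonated.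

6 ⇒ 4 ⇒ 2 + 3. The acyl C5–O1 bond is cut (through 5), then the C2–C(sp) bond. This leaves an aldehyde and a three-carbon alkyne ester, joined by a catalytic enantioselective alkynylation. The forward steps must give the R carbinol with high enantioselectivity, and must semihydrogenate and lactonise under conditions too mild to deprotonate C2.

2 ⇒ 1, 8 ⇒ 7, 22 ⇒ 20 (through 21). Only O–Si bonds are cut; each aryl fragment comes from a commercial phenol by silylation.

## Other disconnections considered

Alternative 1: Ring A is cut at C2–C3 and C4–C5, into a three-atom C2–O1–C5 carbonyl ylide and the C3=C4 alkene of a chiral furanone.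
- **Forward step:** aldehyde A2 would be O-alkylated by triflate A3 and desilylated by fluoride to the ylide, which adds across furanone A1 anti to the menthyloxy group to give the cis-fused bicycle A4 (aryl exo).
- **In favour:** two C–C bonds, ring A and all three ring stereocentres arise in one step, and the 3,4-cis relation is guaranteed by suprafacial addition to a cyclic Z-alkene. On this point, and in bonds formed per step, the alternative is better than the chosen plan, which needs a separate kinetic protonation for C4. The ether oxygen is in place from the start, so no later ring closure is needed (also better).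
- **Against:** regiochemistry and exo selectivity of a non-stabilised ylide are not assured, and an electron-rich aldehyde gives a sluggish, stabilised oxocarbenium precursor. The auxiliary is stoichiometric and must come from the less common (+)-menthol series. The C4 branch of A4 is an acetal carbon at the aldehyde oxidation level, so acetal hydrolysis, aryl-metal addition and benzylic deoxygenation must follow in the presence of the ionisable C2–O1 ether. The C3 carbonyl must still be reduced, and the benzyl ether of A2 must be removed by hydrogenolysis before the cinnamate is attached.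
- **Comparison:** structurally the cycloaddition is more powerful than the chosen key step. Mechanistically it relies on auxiliary-controlled facial selectivity plus an uncertain exo/endo preference, where the chosen plan uses two strong 1,2-inductions from a catalytically set centre. In step economy it is at best equal, because about seven operations would follow A4.
- **Note on A4:** in bicyclo[3.3.0]octane numbering the aryl-bearing carbon is C8 (bonded to the bridgehead that carries the carbonyl C2), not C6. This is also the regiochemistry the polarity of the ylide predicts (nucleophilic CH2 terminus to the β-carbon of A1).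

Alternative 2: The O1–C2 bond is cut, opening ring A to the seco-diol A5, a 2,3-dibenzylbutane-1,4-diol with the syringyl phenol free and the guaiacyl phenol silylated.
- **Forward step:** two-electron anodic oxidation of the free phenol, the most easily oxidised site, would give a p-quinone methide at C2. The C5 hydroxyl would add to it in a 5-exo sense and re-aromatise the ring to give A6; the hydroxyl on the C3 arm could only form an oxetane and should not compete.
- **In favour:** the closure is biomimetic and needs no chemical oxidant, and A6 already carries the free primary alcohol for acylation. The C3/C4 relation of A5 is that of a trans-α,β-dibenzylbutyrolactone, the thermodynamically favoured and most accessible arrangement, so the 3,4-cis relation of ring A comes without effort. On that point the alternative is better than the chosen plan.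
- **Against:** C2 is created last and only under substrate control. The electron-rich guaiacyl ring can trap the quinone methide in a six-membered Friedel–Crafts closure. A6 keeps the free phenol and gains a more oxidisable benzylic ether C–H, so over-oxidation is a real risk. The acylation must then distinguish a primary alcohol from a free phenol.
- **Comparison:** mechanistically this is a late cationic closure whose selectivities are all intramolecular competitions, against an early catalytic setting of C2 in the chosen plan. In step economy the two are about equal: A5 with two different aryl groups would need some six to seven steps, and three more follow A6.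

Alternative 3: The C3–C4 bond and the CH2–aryl bond of the C4 branch are cut, leading to the β-iodo allyl ether A7 and the arylzinc reagent A8.
- **Forward step:** a low-valent nickel catalyst (for example NiBr2·diglyme with a terpyridine ligand) would abstract iodine from A7. The C3 radical closes 5-exo-trig onto the allyl group, and the primary radical is captured by an aryl–nickel species formed from A8; reductive elimination gives the benzyl group of A9.
- **In favour:** two C–C bonds, ring A and two stereocentres form in one step. The chair-like transition state of 5-hexenyl radical closure, with the C2 aryl group pseudo-equatorial, predicts 2,3-trans and 3,4-cis, the natural relative configuration, without a separate operation. The three oxygens of A9 are already differentiated (alkyl versus aryl silyl ethers). In convergence, bonds per step and overall step count (A7 in about four to five steps, three more after A9) the alternative is better than the chosen plan.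
- **Against:** the absolute configuration must be built into A7 beforehand, as a benzylic allyl ether centre next to a secondary iodide; with a para-oxygenated aryl group that centre is prone to ionise during its preparation. Radical diastereoselectivity is a matter of degree. Direct coupling before cyclisation, β-alkoxy elimination from a C3 organometallic and simple reduction of the carbon–iodine bond all compete.
- **Comparison:** the alternative trades certainty of stereocontrol for brevity. Its end game is the equal of the chosen one, since A9 and 19 differ by one silyl group only.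

Key step: step 5

Remarks on the chemistry (assumptions):
- Locants C2–C5 in the running text are those of ring A of the target (lactone carbonyl = C5, α-carbon = C4, β-carbon = C3, γ-carbon = C2); systematic names keep their own numbering. TBS = tert-butyldimethylsilyl.
- The antipode of the ProPhenol ligand is defined by function: it is the one that delivers the alkynyl group to the Si face of 2 (R carbinol); both antipodes are commercial.
- 11 and 12 are mixtures at the carbinol carbon; that centre becomes trigonal in 13.

## Route

Step 1
Reactants: 1 syringaldehyde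
Product: 2 4-(tert-butyldimethylsilyloxy)-3,5-dimethoxybenzaldehyde
Conditions: TBSCl, imidazole, DMF, rt
Reagents that add atoms: tert-butyldimethylsilyl chloride, CC(C)(C)[Si](C)(C)Cl
Why: Imidazole-mediated O-silylation of a phenol; the flanking methoxy groups slow the reaction but make the resulting aryl silyl ether unusually robust toward the later basic and hydride steps.

Step 2
Reactants: 2 4-(TBSO)-3,5-dimethoxybenzaldehyde; 3 methyl propiolate
Product: 4 methyl (R)-4-[4-(TBSO)-3,5-dimethoxyphenyl]-4-hydroxybut-2-ynoate
Conditions: ProPhenol (10 mol %), Me2Zn (3 equiv), Ph3P=O (20 mol %), toluene, 0 to 4 °C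
Reagents that add atoms: none
Why: Catalytic enantioselective alkynylation: the dinuclear zinc–ProPhenol complex binds the aldehyde and the zinc alkynylide of 3 and transfers the alkynyl group to the Si face, setting C2 under catalyst control. Me2Zn is used in place of Et2Zn because its alkyl group does not add to the aldehyde in competition.

Step 3
Reactants: 4 methyl (R)-4-[4-(TBSO)-3,5-dimethoxyphenyl]-4-hydroxybut-2-ynoate
Product: 6 (S)-5-[4-(TBSO)-3,5-dimethoxyphenyl]furan-2(5H)-one, via (Z)-hydroxy enoate 5 (not isolated)
Conditions: H2 (1 atm), Pd/CaCO3 poisoned with Pb(OAc)2 (Lindlar catalyst), quinoline, EtOAc, rt; filter; PPTS (cat.), rt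
Reagents that add atoms: none
Why: Lindlar semihydrogenation adds H2 syn to give the Z-enoate 5, in which the hydroxyl reaches the ester and lactonises with loss of methanol. Only an O–acyl bond forms, so the stereocentre is untouched (the descriptor changes from R to S only because the alkene ranks below the aryl group), and the near-neutral conditions do not deprotonate the acidic C2–H.

Step 4
Reactants: 7 vanillin
Product: 8 4-(tert-butyldimethylsilyloxy)-3-methoxybenzaldehyde
Conditions: TBSCl, imidazole, CH2Cl2, rt
Reagents that add atoms: tert-butyldimethylsilyl chloride, CC(C)(C)[Si](C)(C)Cl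
Why: Standard phenol silylation; the same silyl group as in 2 allows one global deprotection at the end.

Step 5
Reactants: 6 (S)-5-[4-(TBSO)-3,5-dimethoxyphenyl]furan-2(5H)-one; 9 vinylmagnesium bromide; 8 4-(TBSO)-3-methoxybenzaldehyde
Product: 13 (3E,4S,5S)-3-[4-(TBSO)-3-methoxybenzylidene]-5-[4-(TBSO)-3,5-dimethoxyphenyl]-4-vinyldihydrofuran-2(3H)-one, via magnesium enolate 10 (not isolated), via magnesium aldolate 11 (not isolated), via aldol mesylate 12 (not isolated)
Conditions: 9 (2.4 equiv), CuBr·SMe2 (1.2 equiv), THF–Me2S, −78 °C; 6 added slowly, −78 °C; 8 (1.5 equiv), −78 to −40 °C; MsCl, Et3N, −40 to 0 °C; DBU, 0 °C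
Reagents that add atoms: none
Why: The homocuprate formed from 9 and CuBr·SMe2 binds the enoate of 6 on the face opposite the C2 aryl group; oxidative addition to a trivalent copper β-cuprio enolate and reductive elimination form the C3–vinyl bond trans to the aryl group, so the catalytically set C2 centre controls the only new stereocentre (C3) by 1,2-induction. The bromomagnesium enolate 10 then adds through a closed six-membered transition state to aldehyde 8 at C4, anti to the new vinyl group, giving aldolate 11; its two extra centres do not matter, because sulfonylation to 12 and E1cB elimination make C4 trigonal and give the benzylidene isomer with the aryl group anti to the carbonyl (E), the thermodynamically preferred one. The closest known reaction type is the three-component coupling of an organocuprate, a cyclic enoate or enone and an aldehyde, combined with the trans-selective cuprate addition to 5-substituted butenolides. No ring is closed; the step forms two skeletal bonds on the existing ring. The selectivities required are 1,4-addition in preference to removal of the acidic C2–H (secured by the low basicity of the cuprate at −78 °C and by adding 6 slowly to an excess of it), anti facial selectivity (secured by the aryl group next to the accepting carbon) and capture of 10 by 8 before proton transfer (secured by the absence of a proton source and of residual 6). Me3SiCl, a common accelerator of cuprate additions, is left out on purpose, because an O-silylated ketene acetal would not condense with 8 without a separate Lewis acid step. DBU is used briefly at 0 °C so that the C3–H of 13, which is allylic twice over, is not removed and the exocyclic alkene does not move into the ring.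

Step 6
Reactants: 13 (3E,4S,5S)-3-[4-(TBSO)-3-methoxybenzylidene]-5-[4-(TBSO)-3,5-dimethoxyphenyl]-4-vinyldihydrofuran-2(3H)-one
Product: 14 (3R,4S,5S)-3-[4-(TBSO)-3-methoxybenzyl]-5-[4-(TBSO)-3,5-dimethoxyphenyl]-4-vinyldihydrofuran-2(3H)-one
Conditions: Cu(OAc)2·H2O (5 mol %), 1,2-bis(diphenylphosphino)benzene (5 mol %), (EtO)2MeSiH (2 equiv), t-BuOH (2 equiv), toluene, 0 °C to rt
Reagents that add atoms: none
Why: Phosphine-ligated monovalent copper hydride adds hydride 1,4 to the s-cis benzylidene lactone and ignores the unactivated vinyl group (copper hydride conjugate reduction). The copper enolate is then protonated at C4 by the bulky alcohol on the face anti to the adjacent C3 vinyl group, which places the benzyl group cis to it (kinetic, substrate-controlled protonation).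

Step 7
Reactants: 14 (3R,4S,5S)-3-[4-(TBSO)-3-methoxybenzyl]-5-[4-(TBSO)-3,5-dimethoxyphenyl]-4-vinyldihydrofuran-2(3H)-one
Product: 15 (1S,2S,3R)-1-[4-(TBSO)-3,5-dimethoxyphenyl]-3-[4-(TBSO)-3-methoxybenzyl]-2-vinylbutane-1,4-diol
Conditions: LiAlH4, THF, −20 to 0 °C (14 added to the hydride); potassium sodium tartrate work-up
Reagents that add atoms: none
Why: Hydride reduction of a lactone to the 1,4-diol; inverse addition at low temperature keeps hydride in excess so that reduction outruns enolisation at the cis C4 centre, and no stereocentre is touched.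

Step 8
Reactants: 15 (1S,2S,3R)-1-[4-(TBSO)-3,5-dimethoxyphenyl]-3-[4-(TBSO)-3-methoxybenzyl]-2-vinylbutane-1,4-diol
Product: 17 (2S,3S,4R)-2-[4-(TBSO)-3,5-dimethoxyphenyl]-4-[4-(TBSO)-3-methoxybenzyl]-3-vinyltetrahydrofuran, via primary tosylate 16 (not isolated)
Conditions: TsCl (1.1 equiv), pyridine, 0 °C to rt, then 50 °C
Reagents that add atoms: none
Why: Sulfonylation is selective for the unhindered primary hydroxyl; the secondary benzylic hydroxyl then displaces the sulfonate in a 5-exo-tet Williamson-type closure. O1–C5 forms with retention at C2 because the C2–O bond is never broken.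

Step 9
Reactants: 17 (2S,3S,4R)-2-[4-(TBSO)-3,5-dimethoxyphenyl]-4-[4-(TBSO)-3-methoxybenzyl]-3-vinyltetrahydrofuran
Product: 19 [(2S,3R,4R)-2-[4-(TBSO)-3,5-dimethoxyphenyl]-4-[4-(TBSO)-3-methoxybenzyl]tetrahydrofuran-3-yl]methanol, via aldehyde 18 (not isolated)
Conditions: OsO4 (2 mol %), NaIO4 (4 equiv), 2,6-lutidine, dioxane–H2O, rt; EtOAc extraction, extract used directly; NaBH4, MeOH, 0 °C
Reagents that add atoms: sodium periodate, [Na+].[O-]I(=O)(=O)=O (source of the new oxygen, delivered through osmium tetroxide, O=[Os](=O)(=O)=O)
Why: Lemieux–Johnson cleavage of the only alkene gives aldehyde 18, and borohydride reduces it at once. The lutidine buffer and the absence of any isolation keep the epimerisable C3 centre intact, and the protected arenes are inert to the oxidant.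

Step 10
Reactants: 20 ferulic acid
Product: 22 (E)-3-[4-(tert-butyldimethylsilyloxy)-3-methoxyphenyl]prop-2-enoic acid, via bis-silyl derivative 21 (not isolated)
Conditions: TBSCl (2.5 equiv), imidazole, DMF, rt; then AcOH–THF–H2O, rt
Reagents that add atoms: tert-butyldimethylsilyl chloride, CC(C)(C)[Si](C)(C)Cl
Why: Exhaustive silylation followed by selective hydrolysis of the far more labile silyl ester; the aryl silyl ether is stable to dilute acetic acid.

Step 11
Reactants: 19 [(2S,3R,4R)-2-[4-(TBSO)-3,5-dimethoxyphenyl]-4-[4-(TBSO)-3-methoxybenzyl]tetrahydrofuran-3-yl]methanol; 22 (E)-3-[4-(TBSO)-3-methoxyphenyl]prop-2-enoic acid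
Product: 23 [(2S,3R,4R)-2-[4-(TBSO)-3,5-dimethoxyphenyl]-4-[4-(TBSO)-3-methoxybenzyl]tetrahydrofuran-3-yl]methyl (E)-3-[4-(TBSO)-3-methoxyphenyl]prop-2-enoate
Conditions: EDC·HCl, DMAP (cat.), CH2Cl2, 0 °C to rt
Reagents that add atoms: none
Why: Steglich esterification of the only hydroxyl in 19; the conditions are neutral, so neither the benzylic ether nor any stereocentre is at risk.

Step 12
Reactants: 23 tris-TBS ether of the target
Product: 24 [(2S,3R,4R)-2-(4-hydroxy-3,5-dimethoxyphenyl)-4-(4-hydroxy-3-methoxybenzyl)tetrahydrofuran-3-yl]methyl (E)-3-(4-hydroxy-3-methoxyphenyl)prop-2-enoate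
Conditions: Bu4NF, AcOH, THF, 0 °C
Reagents that add atoms: none
Why: Fluoride cleaves the three aryl O–Si bonds; the acetic acid buffer keeps the liberated phenols protonated, so the cinnamate ester is not attacked and the benzylic ether sees no strong acid.

## Compound list

1 | syringaldehyde | COc1cc(C=O)cc(OC)c1O | starting material
2 | 4-(tert-butyldimethylsilyloxy)-3,5-dimethoxybenzaldehyde | COc1cc(C=O)cc(OC)c1O[Si](C)(C)C(C)(C)C | intermediate
3 | methyl propiolate | COC(=O)C#C | starting material
4 | methyl (R)-4-[4-(TBSO)-3,5-dimethoxyphenyl]-4-hydroxybut-2-ynoate | COC(=O)C#C[C@H](O)c1cc(OC)c(O[Si](C)(C)C(C)(C)C)c(OC)c1 | intermediate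
5 | methyl (2Z,4S)-4-[4-(TBSO)-3,5-dimethoxyphenyl]-4-hydroxybut-2-enoate (not isolated) | COC(=O)/C=C\[C@H](O)c1cc(OC)c(O[Si](C)(C)C(C)(C)C)c(OC)c1 | intermediate
6 | (S)-5-[4-(TBSO)-3,5-dimethoxyphenyl]furan-2(5H)-one | O=C1C=C[C@@H](c2cc(OC)c(O[Si](C)(C)C(C)(C)C)c(OC)c2)O1 | intermediate
7 | vanillin | COc1cc(C=O)ccc1O | starting material
8 | 4-(tert-butyldimethylsilyloxy)-3-methoxybenzaldehyde | COc1cc(C=O)ccc1O[Si](C)(C)C(C)(C)C | intermediate
9 | vinylmagnesium bromide | C=C[Mg]Br | starting material
10 | bromomagnesium enolate of the (4S,5S)-5-aryl-4-vinyl lactone (not isolated) | C=C[C@H]1C=C(O[Mg]Br)O[C@@H]1c1cc(OC)c(O[Si](C)(C)C(C)(C)C)c(OC)c1 | intermediate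
11 | bromomagnesium aldolate, (3R,4S,5S)-3-[aryl(oxido)methyl] lactone, carbinol epimers (not isolated) | C=C[C@H]1[C@H](C(O[Mg]Br)c2ccc(O[Si](C)(C)C(C)(C)C)c(OC)c2)C(=O)O[C@@H]1c1cc(OC)c(O[Si](C)(C)C(C)(C)C)c(OC)c1 | intermediate
12 | (3R,4S,5S)-3-[aryl(methanesulfonyloxy)methyl] lactone, carbinol epimers (not isolated) | C=C[C@H]1[C@H](C(OS(C)(=O)=O)c2ccc(O[Si](C)(C)C(C)(C)C)c(OC)c2)C(=O)O[C@@H]1c1cc(OC)c(O[Si](C)(C)C(C)(C)C)c(OC)c1 | intermediate
13 | (3E,4S,5S)-3-[4-(TBSO)-3-methoxybenzylidene]-5-[4-(TBSO)-3,5-dimethoxyphenyl]-4-vinyldihydrofuran-2(3H)-one | C=C[C@H]1/C(=C\c2ccc(O[Si](C)(C)C(C)(C)C)c(OC)c2)C(=O)O[C@@H]1c1cc(OC)c(O[Si](C)(C)C(C)(C)C)c(OC)c1 | intermediate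
14 | (3R,4S,5S)-3-[4-(TBSO)-3-methoxybenzyl]-5-[4-(TBSO)-3,5-dimethoxyphenyl]-4-vinyldihydrofuran-2(3H)-one | C=C[C@H]1[C@@H](Cc2ccc(O[Si](C)(C)C(C)(C)C)c(OC)c2)C(=O)O[C@@H]1c1cc(OC)c(O[Si](C)(C)C(C)(C)C)c(OC)c1 | intermediate
15 | (1S,2S,3R)-1-[4-(TBSO)-3,5-dimethoxyphenyl]-3-[4-(TBSO)-3-methoxybenzyl]-2-vinylbutane-1,4-diol | C=C[C@H]([C@H](O)c1cc(OC)c(O[Si](C)(C)C(C)(C)C)c(OC)c1)[C@@H](Cc1ccc(O[Si](C)(C)C(C)(C)C)c(OC)c1)CO | intermediate
16 | primary 4-toluenesulfonate of 15 (not isolated) | C=C[C@H]([C@H](O)c1cc(OC)c(O[Si](C)(C)C(C)(C)C)c(OC)c1)[C@@H](Cc1ccc(O[Si](C)(C)C(C)(C)C)c(OC)c1)COS(=O)(=O)c1ccc(C)cc1 | intermediate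
17 | (2S,3S,4R)-2-[4-(TBSO)-3,5-dimethoxyphenyl]-4-[4-(TBSO)-3-methoxybenzyl]-3-vinyltetrahydrofuran | C=C[C@H]1[C@@H](Cc2ccc(O[Si](C)(C)C(C)(C)C)c(OC)c2)CO[C@@H]1c1cc(OC)c(O[Si](C)(C)C(C)(C)C)c(OC)c1 | intermediate
18 | (2S,3S,4R)-2-[4-(TBSO)-3,5-dimethoxyphenyl]-4-[4-(TBSO)-3-methoxybenzyl]tetrahydrofuran-3-carbaldehyde (not isolated) | O=C[C@H]1[C@@H](Cc2ccc(O[Si](C)(C)C(C)(C)C)c(OC)c2)CO[C@@H]1c1cc(OC)c(O[Si](C)(C)C(C)(C)C)c(OC)c1 | intermediate
19 | [(2S,3R,4R)-2-[4-(TBSO)-3,5-dimethoxyphenyl]-4-[4-(TBSO)-3-methoxybenzyl]tetrahydrofuran-3-yl]methanol | OC[C@H]1[C@@H](Cc2ccc(O[Si](C)(C)C(C)(C)C)c(OC)c2)CO[C@@H]1c1cc(OC)c(O[Si](C)(C)C(C)(C)C)c(OC)c1 | intermediate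
20 | ferulic acid | COc1cc(/C=C/C(=O)O)ccc1O | starting material
21 | tert-butyldimethylsilyl (E)-3-[4-(TBSO)-3-methoxyphenyl]prop-2-enoate (not isolated) | COc1cc(/C=C/C(=O)O[Si](C)(C)C(C)(C)C)ccc1O[Si](C)(C)C(C)(C)C | intermediate
22 | (E)-3-[4-(TBSO)-3-methoxyphenyl]prop-2-enoic acid | COc1cc(/C=C/C(=O)O)ccc1O[Si](C)(C)C(C)(C)C | intermediate
23 | tris-TBS ether of the target | COc1cc(/C=C/C(=O)OC[C@H]2[C@@H](Cc3ccc(O[Si](C)(C)C(C)(C)C)c(OC)c3)CO[C@@H]2c2cc(OC)c(O[Si](C)(C)C(C)(C)C)c(OC)c2)ccc1O[Si](C)(C)C(C)(C)C | intermediate
24 | CNP0289934.1, [(2S,3R,4R)-2-(4-hydroxy-3,5-dimethoxyphenyl)-4-(4-hydroxy-3-methoxybenzyl)tetrahydrofuran-3-yl]methyl (E)-ferulate | COc1cc(/C=C/C(=O)OC[C@H]2[C@@H](Cc3ccc(O)c(OC)c3)CO[C@@H]2c2cc(OC)c(O)c(OC)c2)ccc1O | target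

## Step count and least certain steps

Total: 12 steps. Longest linear sequence: 10 steps (steps 1, 2, 3, 5, 6, 7, 8, 9, 11, 12); steps 4 and 10 are side branches.

**Step 5 (key step).**
- Most likely to go wrong: deprotonation at C2 of 6 by the organometallic before it adds, which costs enantiopurity or material through the aromatic furanolate. Also possible are reversal of the aldol on warming before the sulfonate is formed, and base-induced migration of the exocyclic alkene into the ring during elimination.
- Fallback: it sets out from 6 and returns at 13, with the conjugate addition and the aldol separated. 6 is treated with 9 under copper catalysis (CuBr·SMe2, 10 mol %) with Me3SiCl at −78 °C, where silyl-accelerated 1,4-addition should outrun deprotonation, to give the silyl ketene acetal (4S,5S)-5-aryl-2-(trimethylsilyloxy)-4-vinyl-4,5-dihydrofuran F1. A Mukaiyama aldol addition of F1 to 8 (BF3·OEt2, CH2Cl2, −78 °C) gives the (3R,4S,5S)-3-[aryl(hydroxy)methyl] lactone F2. F2 is sulfonylated (MsCl, Et3N) to 12 and eliminated with DBU to 13.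

**Step 6.**
- Most likely to go wrong: poor facial selectivity in the protonation at C4, because the C2 aryl group lies on the face from which the proton must come, or epimerisation of the cis product by the copper alkoxide present.
- Fallback: it sets out from 13 and returns at 14. The reduction is run without regard to C4, and the crude mixture of 14 and its C4 epimer, the (3S,4S,5S)-lactone F3, is converted with LiN(i-Pr)2 (THF, −78 °C) into the single lithium enolate F4. F4 is protonated at −78 °C by 2,6-di-tert-butylphenol from the face anti to the vinyl group to give 14.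

**Step 2.**
- Most likely to go wrong: slow alkynyl transfer to an electron-rich, hindered aldehyde with erosion of enantioselectivity by the uncatalysed background reaction; the sense of induction must also be confirmed.
- Fallback: it sets out from 2 and returns at 4, with the stereocentre set by reagent-controlled reduction instead. Lithiated 3 (n-BuLi, THF, −78 °C) is added to 2 to give the racemic carbinol F5. Oxidation (MnO2, CH2Cl2) gives methyl 4-aryl-4-oxobut-2-ynoate F6. Reduction of F6 with B-(3-pinanyl)-9-borabicyclo[3.3.1]nonane from (+)-α-pinene (Alpine-borane), in which the slim alkynyl group takes the crowded position of the boat-like transition state, should give the R carbinol 4 by analogy with simple alkynyl ketones; the antipodal reagent is equally available.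

**Step 8.**
- Most likely to go wrong: competing sulfonylation of the benzylic hydroxyl followed by ionisation at C2 (epimerisation or elimination), or displacement of the primary sulfonate by chloride before the ring closes.
- Fallback: it sets out from 14 and returns at 17 without ever opening the C2–O1 bond's ring. 14 is reduced only to the lactol F7 (i-Bu2AlH, toluene, −78 °C), and the lactol hydroxyl is removed by ionic hydrogenation through the C5 oxocarbenium ion (Et3SiH, BF3·OEt2, CH2Cl2, −78 °C).

**Step 9.**
- Most likely to go wrong: epimerisation at C3 of the aldehyde in the aqueous, periodate-containing medium, or over-oxidation to the hydroxy ketone.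
- Fallback: it sets out from 17 and returns at 19. 17 is dihydroxylated (OsO4 cat., N-methylmorpholine N-oxide, acetone–H2O) to the isolable diol F8. F8 is cleaved under anhydrous, non-basic conditions (Pb(OAc)4, CH2Cl2, −20 °C), and the filtered solution of 18 is reduced immediately with NaBH4 in MeOH to 19.

## Further compounds

F1 | step 5 | (4S,5S)-5-[4-(TBSO)-3,5-dimethoxyphenyl]-2-(trimethylsilyloxy)-4-vinyl-4,5-dihydrofuran | C=C[C@H]1C=C(O[Si](C)(C)C)O[C@@H]1c1cc(OC)c(O[Si](C)(C)C(C)(C)C)c(OC)c1
F2 | step 5 | (3R,4S,5S)-3-{[4-(TBSO)-3-methoxyphenyl](hydroxy)methyl}-5-[4-(TBSO)-3,5-dimethoxyphenyl]-4-vinyldihydrofuran-2(3H)-one, carbinol epimers | C=C[C@H]1[C@H](C(O)c2ccc(O[Si](C)(C)C(C)(C)C)c(OC)c2)C(=O)O[C@@H]1c1cc(OC)c(O[Si](C)(C)C(C)(C)C)c(OC)c1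
F3 | step 6 | (3S,4S,5S)-3-[4-(TBSO)-3-methoxybenzyl]-5-[4-(TBSO)-3,5-dimethoxyphenyl]-4-vinyldihydrofuran-2(3H)-one (C4 epimer of 14 in ring A numbering) | C=C[C@H]1[C@H](Cc2ccc(O[Si](C)(C)C(C)(C)C)c(OC)c2)C(=O)O[C@@H]1c1cc(OC)c(O[Si](C)(C)C(C)(C)C)c(OC)c1
F4 | step 6 | lithium enolate of 14 | C=C[C@H]1C(Cc2ccc(O[Si](C)(C)C(C)(C)C)c(OC)c2)=C(O[Li])O[C@@H]1c1cc(OC)c(O[Si](C)(C)C(C)(C)C)c(OC)c1
F5 | step 2 | racemic methyl 4-[4-(TBSO)-3,5-dimethoxyphenyl]-4-hydroxybut-2-ynoate | COC(=O)C#CC(O)c1cc(OC)c(O[Si](C)(C)C(C)(C)C)c(OC)c1
F6 | step 2 | methyl 4-[4-(TBSO)-3,5-dimethoxyphenyl]-4-oxobut-2-ynoate | COC(=O)C#CC(=O)c1cc(OC)c(O[Si](C)(C)C(C)(C)C)c(OC)c1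
F7 | step 8 | (3R,4S,5S)-3-[4-(TBSO)-3-methoxybenzyl]-5-[4-(TBSO)-3,5-dimethoxyphenyl]-4-vinyltetrahydrofuran-2-ol, anomers | C=C[C@H]1[C@@H](Cc2ccc(O[Si](C)(C)C(C)(C)C)c(OC)c2)C(O)O[C@@H]1c1cc(OC)c(O[Si](C)(C)C(C)(C)C)c(OC)c1
F8 | step 9 | 1-[(2S,3R,4R)-2-[4-(TBSO)-3,5-dimethoxyphenyl]-4-[4-(TBSO)-3-methoxybenzyl]tetrahydrofuran-3-yl]ethane-1,2-diol, carbinol epimers | OCC(O)[C@H]1[C@@H](Cc2ccc(O[Si](C)(C)C(C)(C)C)c(OC)c2)CO[C@@H]1c1cc(OC)c(O[Si](C)(C)C(C)(C)C)c(OC)c1
A1 | alternative 1 | (5S)-5-[(1S,2R,5S)-menthyloxy]furan-2(5H)-one | O=C1C=C[C@@H](O[C@H]2C[C@@H](C)CC[C@@H]2C(C)C)O1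
A2 | alternative 1 | 4-(benzyloxy)-3,5-dimethoxybenzaldehyde | COc1cc(C=O)cc(OC)c1OCc1ccccc1
A3 | alternative 1 | (trimethylsilyl)methyl trifluoromethanesulfonate | C[Si](C)(C)COS(=O)(=O)C(F)(F)F
A4 | alternative 1 | cis-fused 8-[4-(benzyloxy)-3,5-dimethoxyphenyl]-4-menthyloxy-3,7-dioxabicyclo[3.3.0]octan-2-one, aryl exo | O=C1[C@H]2[C@@H]([C@@H](O[C@H]3C[C@@H](C)CC[C@@H]3C(C)C)O1)CO[C@@H]2c1cc(OC)c(OCc2ccccc2)c(OC)c1
A5 | alternative 2 | (2R,3R)-2-(4-hydroxy-3,5-dimethoxybenzyl)-3-[4-(TBSO)-3-methoxybenzyl]butane-1,4-diol | OC[C@H](Cc1cc(OC)c(O)c(OC)c1)[C@@H](Cc1ccc(O[Si](C)(C)C(C)(C)C)c(OC)c1)CO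
A6 | alternative 2 | 5-methoxylariciresinol guaiacyl TBS ether | OC[C@H]1[C@@H](Cc2ccc(O[Si](C)(C)C(C)(C)C)c(OC)c2)CO[C@@H]1c1cc(OC)c(O)c(OC)c1
A7 | alternative 3 | 3-(allyloxy)-2-iodo-3-[4-(TBSO)-3,5-dimethoxyphenyl]propyl TBS ether, benzylic centre as in the target, iodide centre undefined | C=CCO[C@H](c1cc(OC)c(O[Si](C)(C)C(C)(C)C)c(OC)c1)C(I)CO[Si](C)(C)C(C)(C)C
A8 | alternative 3 | [4-(TBSO)-3-methoxyphenyl]zinc bromide | COc1cc([Zn]Br)ccc1O[Si](C)(C)C(C)(C)C
A9 | alternative 3 | 5-methoxylariciresinol tris-TBS ether | CC(C)(C)[Si](C)(C)OC[C@H]1[C@@H](Cc2ccc(O[Si](C)(C)C(C)(C)C)c(OC)c2)CO[C@@H]1c1cc(OC)c(O[Si](C)(C)C(C)(C)C)c(OC)c1
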